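**Strategy.** Moving the C9=C10 enone bond to its β,γ position (C1=C10, eremophilane numbering) uncovers a γ,δ-unsaturated acid, C15–C4–C5–C10=C1, inside ring A. Ring B then becomes a Birch-reduced anisole. Everything therefore rests on the C4–C5 bond, made by Ireland–Claisen rearrangement of a δ-valerolactone whose carbinol carbon C1 carries a 5-methoxy-2-methylcyclohexa-1,4-dienyl group. In one operation the lactone ring is exchanged for carbocyclic ring A, the C1–O stereocentre is relayed to quaternary C5, C15 is released as the acid, and ring B is left as a masked C8 enone. The precursor is a flat aryl lactone made from an aryl Grignard reagent and glutaric anhydride, then Birch reduced.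

Key step: step 5

Remark: eremophilane numbering is used (C1 acyloxy carbon, C4 carboxyl-bearing carbon, C5 quaternary carbon, C7 acrolein-bearing carbon, C8 ketone, C9=C10 enone alkene, C14 methyl on C5, C15 CO2H). β is the face that carries C14, and the given SMILES reads as (1R,4S,5R,7S,4′S,2′E), i.e. 1β-O, 4β-CO2H, 5β-CH3, 7α side chain.

Step 1
Reactants: 1 2-bromo-4-methoxy-1-methylbenzene; 2 glutaric anhydride
Product: 4 5-(5-methoxy-2-methylphenyl)-5-oxopentanoic acid, via aryl Grignard reagent 3 (not isolated)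
Conditions: Mg, THF, 40 °C; cannulate into 2, THF, −78 to 0 °C; 1 M HCl
Reagents that add atoms: magnesium, [Mg] (atoms only in 3)
Why: Acylation of an aryl Grignard reagent by a cyclic anhydride should stop at the keto carboxylate, whose magnesium salt resists a second addition at low temperature, and it fixes C1 on the ring carbon (C10) that lies ortho to the methyl-bearing C5 and meta to the methoxy-bearing C8.

Step 2
Reactants: 4 5-(5-methoxy-2-methylphenyl)-5-oxopentanoic acid
Product: 6 (6S)-6-(5-methoxy-2-methylphenyl)oxan-2-one, via hydroxy acid 5 (not isolated)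
Conditions: RuCl[(S,S)-TsDPEN](p-cymene) (cat.), HCO2H/Et3N 5:2, 40 °C; then PPTS (cat.), PhMe, 40 °C
Reagents that add atoms: none
Why: Noyori–Ikariya asymmetric transfer hydrogenation of an aryl alkyl ketone, in which the (S,S)-catalyst delivers hydride to the Re face through its CH/π contact with the aryl ring, should set the (S)-carbinol at C1, and mild acid closes the δ-lactone, which can be recrystallised.

Step 3
Reactants: 6 (6S)-6-(5-methoxy-2-methylphenyl)oxan-2-one
Product: 8 (5S)-5-hydroxy-5-(5-methoxy-2-methylcyclohexa-1,4-dien-1-yl)pentanoic acid, via lithium hydroxy carboxylate 7 (not isolated)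
Conditions: LiOH (1.0 equiv), THF/H2O, rt, evaporate to dryness; Li, NH3(l)/THF/t-BuOH, −78 to −33 °C; NH4Cl; aq NaH2PO4 (pH 5–6), 0 °C
Reagents that add atoms: lithium hydroxide, [Li+].[OH-]
Why: Saponification followed by Birch reduction: as alkoxide and carboxylate the benzylic C1–O bond and C15 are shielded from reductive cleavage (the behaviour known for 3-methoxybenzyl alcohols), and protonation ortho and meta to the methoxy group leaves the C7=C8 enol ether and the tetrasubstituted C10=C5 alkene.

Step 4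
Reactants: 8 (5S)-5-hydroxy-5-(5-methoxy-2-methylcyclohexa-1,4-dien-1-yl)pentanoic acid
Product: 9 (6S)-6-(5-methoxy-2-methylcyclohexa-1,4-dien-1-yl)oxan-2-one
Conditions: EDC·HCl, DMAP, CH2Cl2, 0 °C to rt
Reagents that add atoms: none
Why: Carbodiimide lactonisation under non-acidic conditions should close the δ-lactone without hydrolysing the enol ether or ionising the dienylic alcohol, and C1 is not touched.

Step 5
Reactants: 9 (6S)-6-(5-methoxy-2-methylcyclohexa-1,4-dien-1-yl)oxan-2-one
Product: 13 (1R,8aR)-8a-methyl-6-oxo-1,2,3,4,6,7,8,8a-octahydronaphthalene-1-carboxylic acid (4α-CO2H, 5β-CH3), via lithium enolate 10 (not isolated), via silyl ketene acetal 11 (not isolated), via TBS ester 12 (not isolated)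
Conditions: LDA, THF, −78 °C; TBSCl, DMPU, −78 °C to rt; switch to PhMe (xylene if needed), 110–140 °C, Ar; then 2 M HCl, THF, rt
Reagents that add atoms: lithium diisopropylamide, [Li+].CC(C)[N-]C(C)C (Li only in 10); tert-butyldimethylsilyl chloride, CC(C)(C)[Si](C)(C)Cl (atoms only in 11 and 12); water, O (ketone oxygen at C8)
Why: LDA and TBSCl convert lactone 9 into the cyclic silyl ketene acetal 11, whose C4=C15–O–C1–C10=C5 array undergoes a concerted suprafacial [3,3] shift that forms C4–C5, breaks C1–O and leaves silyl ester 12; this is the Ireland–Claisen rearrangement of a 6-alkenyl δ-lactone, a known route from lactones to cyclohexenecarboxylic acids. Ring A closes as the six-membered lactone is traded for a six-membered carbocycle (C4 attacks the C5 end of the C10=C5 alkene in a 6-endo sense), and the two-atom C2–C3 tether allows only a boat, bicyclo[2.2.2]-like transition state. C5 is controlled by chirality transfer: C4 can bond only to the alkene face on which the C1–O bond stands, so (1S) should give (5R) with C14 pushed to the β face. C4 is controlled by the ring-locked ketene acetal geometry (C3 cis to the ring oxygen) together with the boat, which puts C15 anti to C14, that is the (4R) epimer, corrected in step 7. The step needs periselectivity and survival of the 1,4-diene: only one allyl unit is within reach of C4, the C7=C8 enol ether is a spectator, the base is used up at −78 °C before the bis-allylic C6 and C9 hydrogens can react, and once C5 is quaternary ring B can no longer aromatise. Aqueous HCl then cleaves the silyl ester and the enol ether and draws C1=C10 into conjugation as C9=C10, as in the Δ5 to Δ4 isomerisation of 3-keto steroids.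

Step 6
Reactants: 13 (1R,8aR)-8a-methyl-6-oxo-1,2,3,4,6,7,8,8a-octahydronaphthalene-1-carboxylic acid
Product: 14 4-methoxybenzyl (1R,8aR)-8a-methyl-6-oxo-1,2,3,4,6,7,8,8a-octahydronaphthalene-1-carboxylate
Conditions: PMBCl, Cs2CO3, Bu4NI (cat.), DMF, rt
Reagents that add atoms: 4-methoxybenzyl chloride, COc1ccc(CCl)cc1
Why: SN2 O-alkylation of the caesium carboxylate is insensitive to the hindrance around the axial C15 carboxyl group and gives an ester that survives strong base and silyl triflate yet leaves under mild acid.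

Step 7
Reactants: 14 4-methoxybenzyl (1R,8aR)-8a-methyl-6-oxo-1,2,3,4,6,7,8,8a-octahydronaphthalene-1-carboxylate
Product: 16 4-methoxybenzyl (1S,8aR)-8a-methyl-6-oxo-1,2,3,4,6,7,8,8a-octahydronaphthalene-1-carboxylate (4β-ester), via dilithium bis-enolate 15 (not isolated)
Conditions: LDA (2.3 equiv), THF, −78 to −30 °C; AcOH, THF, −78 °C
Reagents that add atoms: lithium diisopropylamide, [Li+].CC(C)[N-]C(C)C (Li only in 15)
Why: Deprotonation and kinetic reprotonation: LDA removes C7–H and then C4–H, the planar C4 ester enolate should be protonated on the α face because the axial C14 methyl on the adjacent C5 blocks the β face while the α face lacks one syn-axial hydrogen (C10 is sp2), so C15 ends equatorial β (4S), and the ketone enolate simply returns to the enone.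

Step 8
Reactants: 16 4-methoxybenzyl (1S,8aR)-8a-methyl-6-oxo-1,2,3,4,6,7,8,8a-octahydronaphthalene-1-carboxylate
Product: 18 4-methoxybenzyl (1S,7R,8aR)-8a-methyl-6-oxo-7-(prop-2-en-1-yl)-1,2,3,4,6,7,8,8a-octahydronaphthalene-1-carboxylate (7α-allyl), via cross-conjugated lithium enolate 17 (not isolated)
Conditions: LDA (1.05 equiv), THF, −78 °C; allyl bromide, DMPU, −78 to −30 °C
Reagents that add atoms: lithium diisopropylamide, [Li+].CC(C)[N-]C(C)C (Li only in 17); allyl bromide, C=CCBr
Why: Kinetic α′-alkylation of a cross-conjugated enone enolate: the electrophile should enter at C7 on the α face, away from the 1,3-related axial C14 methyl (as in 2α-alkylation of Δ4-3-keto steroids), which gives the equatorial and also thermodynamically preferred 7α-allyl ketone.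

Step 9
Reactants: 18 7α-allyl enone PMB ester
Product: 19 4-methoxybenzyl (1S,7R,8aR)-6-[(tert-butyldimethylsilyl)oxy]-8a-methyl-7-(prop-2-en-1-yl)-1,2,3,7,8,8a-hexahydronaphthalene-1-carboxylate (C8(OTBS)=C9–C10=C1 dienol ether)
Conditions: TBSOTf, Et3N, CH2Cl2, 0 °C
Reagents that add atoms: tert-butyldimethylsilyl trifluoromethanesulfonate, CC(C)(C)[Si](C)(C)OS(=O)(=O)C(F)(F)F
Why: Soft enolisation with silyl triflate and amine under equilibrating conditions should give the linear dienol silyl ether by loss of the axial C1 hydrogen, as in the formation of 3,5-dienol ethers from Δ4-3-keto steroids, while the tertiary C7–H stays in place.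

Step 10
Reactants: 19 dienol silyl ether
Product: 20 4-methoxybenzyl (1S,4R,7R,8aR)-4-hydroxy-8a-methyl-6-oxo-7-(prop-2-en-1-yl)-1,2,3,4,6,7,8,8a-octahydronaphthalene-1-carboxylate (1β-OH)
Conditions: DMDO, acetone/CH2Cl2, −78 to −20 °C; then aq citric acid, THF, 0 °C
Reagents that add atoms: dimethyldioxirane, CC1(C)OO1
Why: Vinylogous Rubottom oxidation: oxygen is transferred to the electron-rich C1 terminus of the dienol ether much faster than to the terminal allyl alkene, and the stereoelectronically preferred axial (β) attack known from the 6β-hydroxylation of steroid 3,5-dienol ethers should set (1R).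

Step 11
Reactants: 21 (2R)-3-bromo-2-methylpropan-1-ol
Product: 22 (2S)-2-methylhexan-1-ol
Conditions: n-PrMgCl (3 equiv), Li2CuCl4 (cat.), THF, −20 to 0 °C; 1 M HCl
Reagents that add atoms: n-propylmagnesium chloride, CCC[Mg]Cl
Why: Copper-catalysed Grignard cross-coupling (Kochi type) of a primary bromide, run on the magnesium alkoxide, builds the butyl chain without touching the chiral-pool stereocentre, whose descriptor changes from R to S only because the priorities change.

Step 12
Reactants: 22 (2S)-2-methylhexan-1-ol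
Product: 24 ethyl (2E,4S)-2,4-dimethyloct-2-enoate, via aldehyde 23 (not isolated)
Conditions: TEMPO (cat.), PhI(OAc)2, CH2Cl2, rt; then Ph3P=C(Me)CO2Et, rt
Reagents that add atoms: ethyl 2-(triphenyl-λ5-phosphanylidene)propanoate, CCOC(=O)C(C)=P(c1ccccc1)(c1ccccc1)c1ccccc1
Why: One-pot oxoammonium oxidation and Wittig olefination with a stabilised ylide should give the (E)-trisubstituted enoate, and trapping the α-chiral aldehyde as it forms avoids its racemisation.

Step 13
Reactants: 24 ethyl (2E,4S)-2,4-dimethyloct-2-enoate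
Product: 25 (2E,4S)-2,4-dimethyloct-2-enoic acid
Conditions: LiOH, THF/MeOH/H2O, 40 °C; 1 M HCl
Reagents that add atoms: lithium hydroxide, [Li+].[OH-]
Why: Saponification of a conjugated ester leaves the alkene geometry and the γ-stereocentre unchanged because hydroxide does not deprotonate the γ position.

Step 14
Reactants: 20 1β-hydroxy enone PMB ester; 25 (2E,4S)-2,4-dimethyloct-2-enoic acid
Product: 27 4-methoxybenzyl (1S,4R,7R,8aR)-4-{[(2E,4S)-2,4-dimethyloct-2-enoyl]oxy}-8a-methyl-6-oxo-7-(prop-2-en-1-yl)-1,2,3,4,6,7,8,8a-octahydronaphthalene-1-carboxylate, via mixed anhydride 26 (not isolated)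
Conditions: 25, 2,4,6-Cl3C6H2COCl, Et3N, PhMe, rt; then 20, DMAP, rt to 40 °C
Reagents that add atoms: 2,4,6-trichlorobenzoyl chloride, O=C(Cl)c1c(Cl)cc(Cl)cc1Cl (atoms only in 26)
Why: Yamaguchi esterification activates the α-branched enoic acid strongly enough to acylate the hindered axial allylic alcohol with retention at C1 and without E/Z isomerisation of the tiglate-type acyl group.

Step 15
Reactants: 27 fully acylated PMB ester
Product: 28 (1S,4R,7R,8aR)-4-{[(2E,4S)-2,4-dimethyloct-2-enoyl]oxy}-8a-methyl-6-oxo-7-(prop-2-en-1-yl)-1,2,3,4,6,7,8,8a-octahydronaphthalene-1-carboxylic acid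
Conditions: TFA, anisole, CH2Cl2, 0 °C
Reagents that add atoms: none
Why: SN1 acidolysis of the 4-methoxybenzyl ester with a cation scavenger frees C15 before the sensitive acrolein exists, and the C1 ester is safe because its allyl cation would be destabilised by the enone.

Step 16
Reactants: 28 7α-allyl acid
Product: 29 (1S,4R,7S,8aR)-4-{[(2E,4S)-2,4-dimethyloct-2-enoyl]oxy}-8a-methyl-6-oxo-7-(2-oxoethyl)-1,2,3,4,6,7,8,8a-octahydronaphthalene-1-carboxylic acid
Conditions: OsO4 (cat.), NaIO4, 2,6-lutidine, dioxane/H2O, rt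
Reagents that add atoms: osmium tetroxide (catalytic oxygen carrier), O=[Os](=O)(=O)=O; sodium periodate, [Na+].[O-]I(=O)(=O)=O
Why: Lemieux–Johnson cleavage should select the electron-rich monosubstituted alkene over the conjugated C9=C10 and C2′=C3′ alkenes and gives the C11–C12 acetaldehyde unit on C7.

Step 17
Reactants: 29 keto aldehyde acid
Product: 30 integric acid
Conditions: CH2=NMe2+ I−, Et3N, CH2Cl2, rt; dilute citric acid work-up
Reagents that add atoms: N,N-dimethylmethyleneiminium iodide (Eschenmoser's salt), C=[N+](C)C.[I-]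
Why: Mannich reaction of the aldehyde enol at C11 followed by β-elimination of dimethylamine (Eschenmoser methylenation) installs C13 regiospecifically as the 2-substituted acrolein, and C7 keeps its equatorial configuration because only the aldehyde α-carbon is engaged.

**Compound list**
1 | 2-bromo-4-methoxy-1-methylbenzene | COc1ccc(C)c(Br)c1 | starting material
2 | glutaric anhydride | O=C1CCCC(=O)O1 | starting material
3 | (5-methoxy-2-methylphenyl)magnesium bromide | COc1ccc(C)c([Mg]Br)c1 | intermediate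
4 | 5-(5-methoxy-2-methylphenyl)-5-oxopentanoic acid | OC(=O)CCCC(=O)c1cc(OC)ccc1C | intermediate
5 | (5S)-5-hydroxy-5-(5-methoxy-2-methylphenyl)pentanoic acid | OC(=O)CCC[C@H](O)c1cc(OC)ccc1C | intermediate
6 | (6S)-6-(5-methoxy-2-methylphenyl)oxan-2-one | O=C1CCC[C@H](O1)c1cc(OC)ccc1C | intermediate
7 | lithium (5S)-5-hydroxy-5-(5-methoxy-2-methylphenyl)pentanoate | [Li+].[O-]C(=O)CCC[C@H](O)c1cc(OC)ccc1C | intermediate
8 | (5S)-5-hydroxy-5-(5-methoxy-2-methylcyclohexa-1,4-dien-1-yl)pentanoic acid | OC(=O)CCC[C@H](O)C1=C(C)CC=C(OC)C1 | intermediate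
9 | (6S)-6-(5-methoxy-2-methylcyclohexa-1,4-dien-1-yl)oxan-2-one | O=C1CCC[C@H](O1)C1=C(C)CC=C(OC)C1 | intermediate
10 | lithium enolate of 9 | [Li+].[O-]C1=CCC[C@H](O1)C1=C(C)CC=C(OC)C1 | intermediate
11 | (2S)-6-[(tert-butyldimethylsilyl)oxy]-2-(5-methoxy-2-methylcyclohexa-1,4-dien-1-yl)-3,4-dihydro-2H-pyran | CC(C)(C)[Si](C)(C)OC1=CCC[C@H](O1)C1=C(C)CC=C(OC)C1 | intermediate
12 | tert-butyldimethylsilyl (1R,8aR)-6-methoxy-8a-methyl-1,2,3,5,8,8a-hexahydronaphthalene-1-carboxylate | COC1=CC[C@@]2(C)C(=CCC[C@H]2C(=O)O[Si](C)(C)C(C)(C)C)C1 | intermediate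
13 | (1R,8aR)-8a-methyl-6-oxo-1,2,3,4,6,7,8,8a-octahydronaphthalene-1-carboxylic acid | O=C1CC[C@@]2(C)C(=C1)CCC[C@H]2C(=O)O | intermediate
14 | 4-methoxybenzyl (1R,8aR)-8a-methyl-6-oxo-1,2,3,4,6,7,8,8a-octahydronaphthalene-1-carboxylate | O=C1CC[C@@]2(C)C(=C1)CCC[C@H]2C(=O)OCc1ccc(OC)cc1 | intermediate
15 | dilithium bis-enolate of 14 (C7=C8–O− and C4=C15–O−) | [Li+].[Li+].[O-]C1=CC[C@@]2(C)C(=C1)CCCC2=C([O-])OCc1ccc(OC)cc1 | intermediate
16 | 4-methoxybenzyl (1S,8aR)-8a-methyl-6-oxo-1,2,3,4,6,7,8,8a-octahydronaphthalene-1-carboxylate | O=C1CC[C@@]2(C)C(=C1)CCC[C@@H]2C(=O)OCc1ccc(OC)cc1 | intermediate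
17 | cross-conjugated lithium enolate of 16 | [Li+].[O-]C1=CC[C@@]2(C)C(=C1)CCC[C@@H]2C(=O)OCc1ccc(OC)cc1 | intermediate
18 | 4-methoxybenzyl (1S,7R,8aR)-8a-methyl-6-oxo-7-(prop-2-en-1-yl)-1,2,3,4,6,7,8,8a-octahydronaphthalene-1-carboxylate | C=CC[C@@H]1C[C@@]2(C)C(=CC1=O)CCC[C@@H]2C(=O)OCc1ccc(OC)cc1 | intermediate
19 | 4-methoxybenzyl (1S,7R,8aR)-6-[(tert-butyldimethylsilyl)oxy]-8a-methyl-7-(prop-2-en-1-yl)-1,2,3,7,8,8a-hexahydronaphthalene-1-carboxylate | C=CC[C@@H]1C[C@@]2(C)C(C=C1O[Si](C)(C)C(C)(C)C)=CCC[C@@H]2C(=O)OCc1ccc(OC)cc1 | intermediate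
20 | 4-methoxybenzyl (1S,4R,7R,8aR)-4-hydroxy-8a-methyl-6-oxo-7-(prop-2-en-1-yl)-1,2,3,4,6,7,8,8a-octahydronaphthalene-1-carboxylate | C=CC[C@@H]1C[C@@]2(C)C(=CC1=O)[C@H](O)CC[C@@H]2C(=O)OCc1ccc(OC)cc1 | intermediate
21 | (2R)-3-bromo-2-methylpropan-1-ol | OC[C@@H](C)CBr | starting material
22 | (2S)-2-methylhexan-1-ol | OC[C@@H](C)CCCC | intermediate
23 | (2S)-2-methylhexanal | O=C[C@@H](C)CCCC | intermediate
24 | ethyl (2E,4S)-2,4-dimethyloct-2-enoate | CCOC(=O)/C(C)=C/[C@@H](C)CCCC | intermediate
25 | (2E,4S)-2,4-dimethyloct-2-enoic acid | OC(=O)/C(C)=C/[C@@H](C)CCCC | intermediate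
26 | (2E,4S)-2,4-dimethyloct-2-enoic 2,4,6-trichlorobenzoic anhydride | O=C(OC(=O)/C(C)=C/[C@@H](C)CCCC)c1c(Cl)cc(Cl)cc1Cl | intermediate
27 | 4-methoxybenzyl (1S,4R,7R,8aR)-4-{[(2E,4S)-2,4-dimethyloct-2-enoyl]oxy}-8a-methyl-6-oxo-7-(prop-2-en-1-yl)-1,2,3,4,6,7,8,8a-octahydronaphthalene-1-carboxylate | C=CC[C@@H]1C[C@@]2(C)C(=CC1=O)[C@H](OC(=O)/C(C)=C/[C@@H](C)CCCC)CC[C@@H]2C(=O)OCc1ccc(OC)cc1 | intermediate
28 | (1S,4R,7R,8aR)-4-{[(2E,4S)-2,4-dimethyloct-2-enoyl]oxy}-8a-methyl-6-oxo-7-(prop-2-en-1-yl)-1,2,3,4,6,7,8,8a-octahydronaphthalene-1-carboxylic acid | C=CC[C@@H]1C[C@@]2(C)C(=CC1=O)[C@H](OC(=O)/C(C)=C/[C@@H](C)CCCC)CC[C@@H]2C(=O)O | intermediate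
29 | (1S,4R,7S,8aR)-4-{[(2E,4S)-2,4-dimethyloct-2-enoyl]oxy}-8a-methyl-6-oxo-7-(2-oxoethyl)-1,2,3,4,6,7,8,8a-octahydronaphthalene-1-carboxylic acid | O=CC[C@@H]1C[C@@]2(C)C(=CC1=O)[C@H](OC(=O)/C(C)=C/[C@@H](C)CCCC)CC[C@@H]2C(=O)O | intermediate
30 | integric acid, (1S,4R,7S,8aR)-4-{[(2E,4S)-2,4-dimethyloct-2-enoyl]oxy}-8a-methyl-6-oxo-7-(3-oxoprop-1-en-2-yl)-1,2,3,4,6,7,8,8a-octahydronaphthalene-1-carboxylic acid | C=C(C=O)[C@@H]1C[C@@]2(C)C(=CC1=O)[C@H](OC(=O)/C(C)=C/[C@@H](C)CCCC)CC[C@@H]2C(=O)O | target

**Total step count:** 17. **Longest linear sequence:** 14 (steps 1–10 and 14–17).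

**Steps most likely to fail**

1. Step 5.
   - Risk: in the boat the C1–C2 bond must lie in the plane of the C10=C5 alkene, next to C14, so allylic 1,3-strain raises the barrier. At the higher temperature then needed, three processes may outrun the rearrangement: O-to-C silyl shift of the ketene acetal, its adventitious hydrolysis, and oxidative aromatisation of ring B.
   - Fallback (open-chain chair Ireland–Claisen, then ring closure by metathesis), setting out from 3: acylation of 3 with N-methoxy-N-methylacetamide should give aryl methyl ketone F1. Transfer hydrogenation with the (R,R)-catalyst should give (R)-carbinol F2, and Birch reduction of its alkoxide should give dienyl carbinol F3. Esterification with hex-5-enoic acid (EDC, DMAP) gives hex-5-enoate F4.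
   - LDA and TMSCl in THF without a polar additive, then warming, should take F4 through a chair with hydrogen, not carbon, facing C14. This gives acid F5, which carries (4S,5R) and an (E)-ethylidene group on C10.
   - Ring-closing metathesis (Hoveyda–Grubbs II) closes C1=C10 to bicyclic acid F6, aqueous HCl gives enone acid F7, and PMBCl/Cs2CO3 returns to the route at 16. Steps 6 and 7 are then no longer needed.

2. Step 7.
   - Risk: removal of the hindered C4 hydrogen next to the quaternary centre may be slow or incomplete, the amide base may attack the PMB ester instead, and some protonation may leak to the β face.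
   - Fallback (ketene alcoholysis instead of ester enolate protonation), setting out from 13: oxalyl chloride with catalytic DMF should give acid chloride F8, in which C4–H is far more acidic. Et3N eliminates HCl to give ketene F9.
   - 4-Methoxybenzyl alcohol adds in the ketene plane, and the resulting enol is protonated from the open α face. This returns to the route at 16 and skips 14.

3. Step 10.
   - Risk: facial selectivity may be poor, because attack anti to C14 on the α face competes with axial β attack. Oxidation of the allyl group may also compete.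
   - Fallback (make the α-alcohol on purpose and invert it with the acid), setting out from 19: desilylation with Bu4NF/AcOH at −78 °C, which protonates C9 kinetically, should give β,γ-unsaturated ketone F10. mCPBA should attack C1=C10 anti to C14 to give 1α,10α-epoxide F11.
   - Et3N opens F11 by β-elimination to 1α-alcohol F12. Mitsunobu esterification of F12 with 25 (PPh3, DIAD) inverts C1 and returns to the route at 27.

**Further compounds**
F1 | step 5 | 1-(5-methoxy-2-methylphenyl)ethan-1-one | CC(=O)c1cc(OC)ccc1C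
F2 | step 5 | (1R)-1-(5-methoxy-2-methylphenyl)ethan-1-ol | C[C@@H](O)c1cc(OC)ccc1C
F3 | step 5 | (1R)-1-(5-methoxy-2-methylcyclohexa-1,4-dien-1-yl)ethan-1-ol | C[C@@H](O)C1=C(C)CC=C(OC)C1
F4 | step 5 | (1R)-1-(5-methoxy-2-methylcyclohexa-1,4-dien-1-yl)ethyl hex-5-enoate | C=CCCCC(=O)O[C@H](C)C1=C(C)CC=C(OC)C1
F5 | step 5 | (2S)-2-[(1R,6E)-6-ethylidene-4-methoxy-1-methylcyclohex-3-en-1-yl]hex-5-enoic acid | COC1=CC[C@](C)([C@H](CCC=C)C(=O)O)/C(=C/C)C1
F6 | step 5 | (1S,8aR)-6-methoxy-8a-methyl-1,2,3,5,8,8a-hexahydronaphthalene-1-carboxylic acid | COC1=CC[C@@]2(C)C(=CCC[C@@H]2C(=O)O)C1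
F7 | step 5 | (1S,8aR)-8a-methyl-6-oxo-1,2,3,4,6,7,8,8a-octahydronaphthalene-1-carboxylic acid | O=C1CC[C@@]2(C)C(=C1)CCC[C@@H]2C(=O)O
F8 | step 7 | (1R,8aR)-8a-methyl-6-oxo-1,2,3,4,6,7,8,8a-octahydronaphthalene-1-carbonyl chloride | O=C1CC[C@@]2(C)C(=C1)CCC[C@H]2C(=O)Cl
F9 | step 7 | (4aS)-4a-methyl-5-(oxomethylidene)-4,4a,5,6,7,8-hexahydronaphthalen-2(3H)-one (ketene) | O=C1CC[C@@]2(C)C(=C1)CCCC2=C=O
F10 | step 10 | 4-methoxybenzyl (1S,7R,8aR)-8a-methyl-6-oxo-7-(prop-2-en-1-yl)-1,2,3,5,6,7,8,8a-octahydronaphthalene-1-carboxylate (C1=C10 alkene) | C=CC[C@@H]1C[C@@]2(C)C(CC1=O)=CCC[C@@H]2C(=O)OCc1ccc(OC)cc1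
F11 | step 10 | 1α,10α-epoxide of F10 | C=CC[C@@H]1C[C@@]2(C)[C@@]3(CC1=O)O[C@H]3CC[C@@H]2C(=O)OCc1ccc(OC)cc1
F12 | step 10 | 4-methoxybenzyl (1S,4S,7R,8aR)-4-hydroxy-8a-methyl-6-oxo-7-(prop-2-en-1-yl)-1,2,3,4,6,7,8,8a-octahydronaphthalene-1-carboxylate (1α-OH) | C=CC[C@@H]1C[C@@]2(C)C(=CC1=O)[C@@H](O)CC[C@@H]2C(=O)OCc1ccc(OC)cc1
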